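**Plan**

Ring B is numbered B1 (bears the 2-methylbutanoyl group), B2/B4/B6 (hydroxyls), B3 (CH2 to acetyl ring A) and B5 (CH2 to isobutyryl ring C).
Retrosynthesis: the seven O-benzyl groups and the B1–C(=O) bond are cut first (late Friedel–Crafts acylation). Ring B is then cut at B4–B5 and B6–B1, leaving a ring A 4-(arylmethyl)-3-siloxycyclobutenone and a ring C 3-aryl-1-siloxypropyne.
The enabling feature is the strict alternation on ring B of oxygen (B2, B4, B6) and carbon substituents (B1, B3, B5), with both CH2 links flanking the B4 oxygen. A 3-siloxycyclobutenone and a siloxyalkyne merge into exactly this pattern.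
Forward: rings A and C are each made from 2,4,6-trihydroxytoluene (C-acylation, benzyl/benzyl/methyl differentiation of the hydroxyls, bromination, cross-coupling of the side chain). Ring B is the only ring built, and it is built last, joining the halves in a fixed order.
The silyl ethers are then exchanged for benzyl ethers, B1 is acylated and all benzyl groups are removed by hydrogenolysis.
Stereochemistry: the single (R) centre comes from (R)-2-methylbutanoic acid, introduced in the penultimate step without base. The racemic C4 centre of the cyclobutenone vanishes on aromatisation.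

Key step: step 14

Abbreviations: ArA = 3-acetyl-2,6-bis(benzyloxy)-4-methoxy-5-methylphenyl (ring A unit); ArC = 2,6-bis(benzyloxy)-4-methoxy-3-methyl-5-(2-methylpropanoyl)phenyl (ring C unit).
Assumption: the parent ynol silyl ether (triisopropylsilyloxy)ethyne, the ketenophile of step 6, is taken to be at hand as a distilled reagent kept cold under argon; all other inputs are catalogue chemicals.

**Ring A half**

Step 1
Reactants: 1 2,4,6-trihydroxytoluene; 2 acetyl chloride
Product: 3 1-(2,4,6-trihydroxy-3-methylphenyl)ethan-1-one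
Conditions: AlCl3 (3.5 equiv), PhNO2–CH2Cl2, 0 °C to 50 °C; then ice/aq. HCl
Reagents that add atoms: none
Why: Friedel–Crafts C-acylation at one of the two equivalent free positions of the phloroglucinol nucleus, the first acyl group deactivating the ring against a second acylation.

Step 2
Reactants: 3 1-(2,4,6-trihydroxy-3-methylphenyl)ethan-1-one
Product: 5 1-[4,6-bis(benzyloxy)-2-methoxy-3-methylphenyl]ethan-1-one, via chelated phenol 4 (not isolated)
Conditions: BnBr (2.05 equiv), K2CO3 (4 equiv), DMF, rt; then MeI (3 equiv), 50 °C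
Reagents that add atoms: benzyl bromide BrCc1ccccc1; iodomethane CI
Why: Williamson etherification in order of acidity and access: the para hydroxyl and the ortho hydroxyl next to the ring hydrogen are benzylated first, while the hydroxyl wedged between the C-methyl group and the hydrogen-bonding ketone reacts last and takes the methyl group.

Step 3
Reactants: 5 1-[4,6-bis(benzyloxy)-2-methoxy-3-methylphenyl]ethan-1-one
Product: 6 1-[2,4-bis(benzyloxy)-3-bromo-6-methoxy-5-methylphenyl]ethan-1-one
Conditions: NBS (1.05 equiv), MeCN, 0 °C to rt, dark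
Reagents that add atoms: N-bromosuccinimide O=C1CCC(=O)N1Br
Why: electrophilic aromatic bromination at the only free ring carbon, which is activated by two ortho benzyloxy groups and the para methoxy group.

Step 4
Reactants: 6 1-[2,4-bis(benzyloxy)-3-bromo-6-methoxy-5-methylphenyl]ethan-1-one; 7 (3-ethoxy-3-oxopropyl)zinc bromide
Product: 8 ethyl 3-(ArA)propanoate
Conditions: Pd(OAc)2 (3 mol%), SPhos (2-dicyclohexylphosphino-2',6'-dimethoxybiphenyl, 6 mol%), THF, 60 °C
Reagents that add atoms: none
Why: Negishi cross-coupling, in which the alkylzinc halide tolerates ketone and ester and the bulky biaryl phosphine promotes oxidative addition and reductive elimination at the di-ortho-substituted, electron-rich bromide.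

Step 5
Reactants: 8 ethyl 3-(ArA)propanoate
Product: 9 3-(ArA)propanoic acid
Conditions: LiOH·H2O, THF–MeOH–H2O, rt; then 1 M HCl
Reagents that add atoms: lithium hydroxide (hydroxide oxygen) [Li+].[OH-]
Why: saponification of an unhindered ethyl ester, which should leave the hindered aryl ketone and the benzyl ethers untouched.

Step 6
Reactants: 9 3-(ArA)propanoic acid; 10 (triisopropylsilyloxy)ethyne
Product: 13 racemic 4-(ArA-methyl)-3-(triisopropylsilyloxy)cyclobut-2-en-1-one, via acid chloride 11 (not isolated), via ketene 12 (not isolated)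
Conditions: (COCl)2, DMF (cat.), CH2Cl2, 0 °C to rt, evaporate; then slow addition to 10 (2 equiv) and Et3N (1.2 equiv), Et2O, 0 °C to rt
Reagents that add atoms: none
Why: dehydrochlorination of the acid chloride gives the aldoketene at low stationary concentration, and the excess ynol ether traps it in a regioselective ketene–alkyne [2+2] cycloaddition (nucleophilic CH terminus to the ketene carbonyl carbon), which places the arylmethyl group at C4 and hydrogen at C2; C4 forms racemic and is destroyed in step 14.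

**Ring C half**

Step 7
Reactants: 1 2,4,6-trihydroxytoluene; 14 2-methylpropanoyl chloride
Product: 15 2-methyl-1-(2,4,6-trihydroxy-3-methylphenyl)propan-1-one
Conditions: AlCl3 (3.5 equiv), PhNO2–CH2Cl2, 0 °C to 50 °C; then ice/aq. HCl
Reagents that add atoms: none
Why: Friedel–Crafts C-acylation of the phloroglucinol nucleus, as in step 1.

Step 8
Reactants: 15 2-methyl-1-(2,4,6-trihydroxy-3-methylphenyl)propan-1-one
Product: 17 1-[4,6-bis(benzyloxy)-2-methoxy-3-methylphenyl]-2-methylpropan-1-one, via chelated phenol 16 (not isolated)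
Conditions: BnBr (2.05 equiv), K2CO3 (4 equiv), DMF, rt; then MeI (3 equiv), 50 °C
Reagents that add atoms: benzyl bromide BrCc1ccccc1; iodomethane CI
Why: the same graded Williamson etherification as in step 2, the chelated hydroxyl next to the C-methyl group being the last to react and the one that is methylated.

Step 9
Reactants: 17 1-[4,6-bis(benzyloxy)-2-methoxy-3-methylphenyl]-2-methylpropan-1-one
Product: 18 1-[2,4-bis(benzyloxy)-3-bromo-6-methoxy-5-methylphenyl]-2-methylpropan-1-one
Conditions: NBS (1.05 equiv), MeCN, 0 °C to rt, dark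
Reagents that add atoms: N-bromosuccinimide O=C1CCC(=O)N1Br
Why: electrophilic aromatic bromination at the single free, doubly ortho-oxygenated ring carbon.

Step 10
Reactants: 18 1-[2,4-bis(benzyloxy)-3-bromo-6-methoxy-5-methylphenyl]-2-methylpropan-1-one; 19 allyltributylstannane
Product: 20 3-(ArC)prop-1-ene
Conditions: Pd(PPh3)4 (5 mol%), PhMe, 110 °C
Reagents that add atoms: none
Why: Stille cross-coupling transfers the allyl group under neutral conditions that the aryl ketone tolerates.

Step 11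
Reactants: 20 3-(ArC)prop-1-ene
Product: 21 2-(ArC)acetaldehyde
Conditions: OsO4 (2 mol%), NaIO4 (4 equiv), 2,6-lutidine (2 equiv), dioxane–H2O 3:1, rt
Reagents that add atoms: osmium tetroxide (catalytic oxygen carrier) O=[Os](=O)(=O)=O; sodium periodate [Na+].[O-]I(=O)(=O)=O
Why: Lemieux–Johnson oxidative cleavage of the terminal alkene, with 2,6-lutidine suppressing over-oxidation, should give the arylacetaldehyde without touching the hexasubstituted arene.

Step 12
Reactants: 21 2-(ArC)acetaldehyde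
Product: 22 3-(ArC)prop-1-yne
Conditions: dimethyl (1-diazo-2-oxopropyl)phosphonate (1.3 equiv), K2CO3 (2 equiv), MeOH, 0 °C to rt
Reagents that add atoms: dimethyl (1-diazo-2-oxopropyl)phosphonate COP(=O)(OC)C(=[N+]=[N-])C(C)=O
Why: Ohira–Bestmann (Seyferth–Gilbert type) homologation, in which the diazomethylphosphonate anion adds to the aldehyde and loss of phosphate and N2 with a 1,2-hydrogen shift gives the terminal alkyne under carbonate conditions mild enough to leave the propargylic arene unisomerised.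

Step 13
Reactants: 22 3-(ArC)prop-1-yne
Product: 25 3-(ArC)-1-(triisopropylsilyloxy)prop-1-yne, via lithium acetylide 23 (not isolated), via lithium ynolate 24 (not isolated)
Conditions: t-BuOOH (1.1 equiv) and LiN(SiMe3)2 (2.2 equiv), THF, −78 °C; add 22, −78 °C to 0 °C; then iPr3SiOTf (1.2 equiv), −78 °C to 0 °C
Reagents that add atoms: tert-butyl hydroperoxide CC(C)(C)OO; triisopropylsilyl trifluoromethanesulfonate CC(C)[Si](OS(=O)(=O)C(F)(F)F)(C(C)C)C(C)C
Why: the lithium acetylide is oxidised at carbon by electrophilic lithium tert-butyl peroxide to the ynolate, which the hard, bulky silyl triflate captures on oxygen (acetylide oxidation–O-silylation route to siloxyalkynes), while the amide base is too weak and hindered to enolise the di-ortho-substituted aryl isopropyl ketone at low temperature.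

**Union and endgame**

Step 14
Reactants: 13 racemic 4-(ArA-methyl)-3-(triisopropylsilyloxy)cyclobut-2-en-1-one; 25 3-(ArC)-1-(triisopropylsilyloxy)prop-1-yne
Product: 30 2-(ArA-methyl)-6-(ArC-methyl)-3,5-bis(triisopropylsilyloxy)phenol, via vinylketene 26 (not isolated), via vinylcyclobutenone 27 (not isolated), via dienylketene 28 (not isolated), via cyclohexadienone 29 (not isolated)
Conditions: 13 (1.0 equiv), 25 (1.2 equiv), PhMe (0.3 M), Ar, 80 °C then 110 °C
Reagents that add atoms: none
Why: Heating opens cyclobutenone 13 by 4π-electrocyclic cleavage of its C1–C4 bond to vinylketene 26; the nucleophilic, oxygen-free carbon of ynol ether 25 attacks the ketene carbonyl carbon and the adduct closes to vinylcyclobutenone 27 ([2+2], forming B4–B5 and B6–B1), which reopens to dienylketene 28 and closes by thermal disrotatory 6π-electrocyclisation (re-forming B3–B4) to cyclohexadienone 29, whose enolisation gives the phenol. The closest known reaction type is the Danheiser benzannulation of cyclobutenones with siloxyalkynes, which delivers resorcinol monosilyl ethers; here the 3-siloxy group of 13 supplies the third oxygen. Ring B is the only ring closed, as a six-membered carbocycle by 6π-electrocyclisation of the triene terminus onto the ketene carbon. No stereocentre is created, because the racemic C4 of 13 and the sp3 carbons of 27 and 29 all end as aromatic carbons. The selectivity needed is regiochemical and is fixed by the polarity of the partners (electrophilic ketene carbon, nucleophilic β-carbon of the ynol ether), which puts the ring C arylmethyl group ortho and its siloxy group meta to the new hydroxyl, while outward rotation of the arylmethyl group in the first ring opening keeps it clear of a 1,5-hydrogen shift. The medium is neutral and aprotic, so the benzyl ethers, both aryl ketones and the silyl ethers should remain spectators.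

Step 15
Reactants: 30 2-(ArA-methyl)-6-(ArC-methyl)-3,5-bis(triisopropylsilyloxy)phenol
Product: 32 1,3,5-tris(benzyloxy)-2-(ArA-methyl)-4-(ArC-methyl)benzene, via triol 31 (not isolated)
Conditions: Bu4NF (2.3 equiv), THF, 0 °C; then BnBr (4.5 equiv), K2CO3 (3 equiv), DMF, rt to 40 °C, under Ar
Reagents that add atoms: benzyl bromide BrCc1ccccc1
Why: fluoride cleaves both aryl silyl ethers, and the tetrabutylammonium phenoxides together with the B4 phenol are O-benzylated (Williamson) in a dipolar aprotic medium that favours O- over C-alkylation, so that ring B enters the acylation as a tris(ether) with B1 as its only free carbon.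

Step 16
Reactants: 32 1,3,5-tris(benzyloxy)-2-(ArA-methyl)-4-(ArC-methyl)benzene; 33 (R)-2-methylbutanoic acid
Product: 35 (2R)-1-[2,4,6-tris(benzyloxy)-3-(ArA-methyl)-5-(ArC-methyl)phenyl]-2-methylbutan-1-one, via mixed anhydride 34 (not isolated)
Conditions: 33 (1.5 equiv) premixed with (CF3CO)2O (3 equiv), CH2Cl2, 0 °C; add 32, 0 °C to rt
Reagents that add atoms: none
Why: Friedel–Crafts acylation by the mixed carboxylic–trifluoroacetic anhydride at B1, the only unsubstituted carbon of the only activated ring (rings A and C are hexasubstituted and acyl-deactivated); no base and no strong Lewis acid are present, so the α-stereocentre, which takes no part in the bond formation, should be carried over as (R).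

Step 17
Reactants: 35 (2R)-1-[2,4,6-tris(benzyloxy)-3-(ArA-methyl)-5-(ArC-methyl)phenyl]-2-methylbutan-1-one
Product: 36 the target (2R)-1-(3-{[3-acetyl-2,6-dihydroxy-4-methoxy-5-methylphenyl]methyl}-5-{[2,6-dihydroxy-4-methoxy-3-methyl-5-(2-methylpropanoyl)phenyl]methyl}-2,4,6-trihydroxyphenyl)-2-methylbutan-1-one
Conditions: H2 (1 atm), 10% Pd/C, EtOAc–MeOH, rt
Reagents that add atoms: none
Why: hydrogenolysis of all seven aryl benzyl ethers under neutral conditions, which should leave the hindered, hydrogen-bonded aryl ketones and the α-stereocentre unchanged.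

**Compound list**

1 | 2,4,6-trihydroxytoluene (2-methylbenzene-1,3,5-triol) | Cc1c(O)cc(O)cc1O | starting material
2 | acetyl chloride | CC(=O)Cl | starting material
3 | 1-(2,4,6-trihydroxy-3-methylphenyl)ethan-1-one | CC(=O)c1c(O)c(C)c(O)cc1O | intermediate
4 | 1-[4,6-bis(benzyloxy)-2-hydroxy-3-methylphenyl]ethan-1-one | CC(=O)c1c(O)c(C)c(OCc2ccccc2)cc1OCc1ccccc1 | intermediate (not isolated)
5 | 1-[4,6-bis(benzyloxy)-2-methoxy-3-methylphenyl]ethan-1-one | CC(=O)c1c(OC)c(C)c(OCc2ccccc2)cc1OCc1ccccc1 | intermediate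
6 | 1-[2,4-bis(benzyloxy)-3-bromo-6-methoxy-5-methylphenyl]ethan-1-one | CC(=O)c1c(OC)c(C)c(OCc2ccccc2)c(Br)c1OCc1ccccc1 | intermediate
7 | (3-ethoxy-3-oxopropyl)zinc bromide | CCOC(=O)CC[Zn]Br | starting material
8 | ethyl 3-[3-acetyl-2,6-bis(benzyloxy)-4-methoxy-5-methylphenyl]propanoate | CCOC(=O)CCc1c(OCc2ccccc2)c(C)c(OC)c(C(C)=O)c1OCc1ccccc1 | intermediate
9 | 3-[3-acetyl-2,6-bis(benzyloxy)-4-methoxy-5-methylphenyl]propanoic acid | OC(=O)CCc1c(OCc2ccccc2)c(C)c(OC)c(C(C)=O)c1OCc1ccccc1 | intermediate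
10 | (triisopropylsilyloxy)ethyne | C#CO[Si](C(C)C)(C(C)C)C(C)C | starting material
11 | 3-[3-acetyl-2,6-bis(benzyloxy)-4-methoxy-5-methylphenyl]propanoyl chloride | ClC(=O)CCc1c(OCc2ccccc2)c(C)c(OC)c(C(C)=O)c1OCc1ccccc1 | intermediate (not isolated)
12 | 3-[3-acetyl-2,6-bis(benzyloxy)-4-methoxy-5-methylphenyl]prop-1-en-1-one (arylmethylketene) | O=C=CCc1c(OCc2ccccc2)c(C)c(OC)c(C(C)=O)c1OCc1ccccc1 | intermediate (not isolated)
13 | racemic 4-{[3-acetyl-2,6-bis(benzyloxy)-4-methoxy-5-methylphenyl]methyl}-3-(triisopropylsilyloxy)cyclobut-2-en-1-one | O=C1C=C(O[Si](C(C)C)(C(C)C)C(C)C)C1Cc1c(OCc2ccccc2)c(C)c(OC)c(C(C)=O)c1OCc1ccccc1 | intermediate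
14 | 2-methylpropanoyl chloride | CC(C)C(=O)Cl | starting material
15 | 2-methyl-1-(2,4,6-trihydroxy-3-methylphenyl)propan-1-one | CC(C)C(=O)c1c(O)c(C)c(O)cc1O | intermediate
16 | 1-[4,6-bis(benzyloxy)-2-hydroxy-3-methylphenyl]-2-methylpropan-1-one | CC(C)C(=O)c1c(O)c(C)c(OCc2ccccc2)cc1OCc1ccccc1 | intermediate (not isolated)
17 | 1-[4,6-bis(benzyloxy)-2-methoxy-3-methylphenyl]-2-methylpropan-1-one | CC(C)C(=O)c1c(OC)c(C)c(OCc2ccccc2)cc1OCc1ccccc1 | intermediate
18 | 1-[2,4-bis(benzyloxy)-3-bromo-6-methoxy-5-methylphenyl]-2-methylpropan-1-one | CC(C)C(=O)c1c(OC)c(C)c(OCc2ccccc2)c(Br)c1OCc1ccccc1 | intermediate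
19 | allyltributylstannane | C=CC[Sn](CCCC)(CCCC)CCCC | starting material
20 | 1-[2,4-bis(benzyloxy)-6-methoxy-5-methyl-3-(prop-2-en-1-yl)phenyl]-2-methylpropan-1-one | C=CCc1c(OCc2ccccc2)c(C)c(OC)c(C(=O)C(C)C)c1OCc1ccccc1 | intermediate
21 | 2-[2,6-bis(benzyloxy)-4-methoxy-3-methyl-5-(2-methylpropanoyl)phenyl]acetaldehyde | O=CCc1c(OCc2ccccc2)c(C)c(OC)c(C(=O)C(C)C)c1OCc1ccccc1 | intermediate
22 | 1-[2,4-bis(benzyloxy)-6-methoxy-5-methyl-3-(prop-2-yn-1-yl)phenyl]-2-methylpropan-1-one | C#CCc1c(OCc2ccccc2)c(C)c(OC)c(C(=O)C(C)C)c1OCc1ccccc1 | intermediate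
23 | lithium acetylide of 22 | [Li]C#CCc1c(OCc2ccccc2)c(C)c(OC)c(C(=O)C(C)C)c1OCc1ccccc1 | intermediate (not isolated)
24 | lithium 3-[2,6-bis(benzyloxy)-4-methoxy-3-methyl-5-(2-methylpropanoyl)phenyl]prop-1-yn-1-olate | [Li]OC#CCc1c(OCc2ccccc2)c(C)c(OC)c(C(=O)C(C)C)c1OCc1ccccc1 | intermediate (not isolated)
25 | 1-{2,4-bis(benzyloxy)-6-methoxy-5-methyl-3-[3-(triisopropylsilyloxy)prop-2-yn-1-yl]phenyl}-2-methylpropan-1-one | CC(C)[Si](C(C)C)(C(C)C)OC#CCc1c(OCc2ccccc2)c(C)c(OC)c(C(=O)C(C)C)c1OCc1ccccc1 | intermediate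
26 | (3Z)-5-(ArA)-3-(triisopropylsilyloxy)penta-1,3-dien-1-one (vinylketene) | O=C=C/C(O[Si](C(C)C)(C(C)C)C(C)C)=C/Cc1c(OCc2ccccc2)c(C)c(OC)c(C(C)=O)c1OCc1ccccc1 | intermediate (not isolated)
27 | racemic 4-[(1Z)-3-(ArA)-1-(triisopropylsilyloxy)prop-1-en-1-yl]-2-(ArC-methyl)-3-(triisopropylsilyloxy)cyclobut-2-en-1-one | O=C1C(Cc2c(OCc3ccccc3)c(C)c(OC)c(C(=O)C(C)C)c2OCc2ccccc2)=C(O[Si](C(C)C)(C(C)C)C(C)C)C1/C(O[Si](C(C)C)(C(C)C)C(C)C)=C/Cc1c(OCc2ccccc2)c(C)c(OC)c(C(C)=O)c1OCc1ccccc1 | intermediate (not isolated)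
28 | (3E,5Z)-7-(ArA)-2-(ArC-methyl)-3,5-bis(triisopropylsilyloxy)hepta-1,3,5-trien-1-one (dienylketene) | O=C=C(Cc1c(OCc2ccccc2)c(C)c(OC)c(C(=O)C(C)C)c1OCc1ccccc1)/C(O[Si](C(C)C)(C(C)C)C(C)C)=C\C(O[Si](C(C)C)(C(C)C)C(C)C)=C\Cc1c(OCc2ccccc2)c(C)c(OC)c(C(C)=O)c1OCc1ccccc1 | intermediate (not isolated)
29 | racemic 6-(ArA-methyl)-2-(ArC-methyl)-3,5-bis(triisopropylsilyloxy)cyclohexa-2,4-dien-1-one | O=C1C(Cc2c(OCc3ccccc3)c(C)c(OC)c(C(=O)C(C)C)c2OCc2ccccc2)=C(O[Si](C(C)C)(C(C)C)C(C)C)C=C(O[Si](C(C)C)(C(C)C)C(C)C)C1Cc1c(OCc2ccccc2)c(C)c(OC)c(C(C)=O)c1OCc1ccccc1 | intermediate (not isolated)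
30 | 2-(ArA-methyl)-6-(ArC-methyl)-3,5-bis(triisopropylsilyloxy)phenol (ring B: B4 OH, B2 and B6 silyl ethers, B1 H) | Oc1c(Cc2c(OCc3ccccc3)c(C)c(OC)c(C(=O)C(C)C)c2OCc2ccccc2)c(O[Si](C(C)C)(C(C)C)C(C)C)cc(O[Si](C(C)C)(C(C)C)C(C)C)c1Cc1c(OCc2ccccc2)c(C)c(OC)c(C(C)=O)c1OCc1ccccc1 | intermediate
31 | 2-(ArA-methyl)-4-(ArC-methyl)benzene-1,3,5-triol | Oc1cc(O)c(Cc2c(OCc3ccccc3)c(C)c(OC)c(C(=O)C(C)C)c2OCc2ccccc2)c(O)c1Cc1c(OCc2ccccc2)c(C)c(OC)c(C(C)=O)c1OCc1ccccc1 | intermediate (not isolated)
32 | 1,3,5-tris(benzyloxy)-2-(ArA-methyl)-4-(ArC-methyl)benzene | c1ccccc1COc1cc(OCc2ccccc2)c(Cc2c(OCc3ccccc3)c(C)c(OC)c(C(=O)C(C)C)c2OCc2ccccc2)c(OCc2ccccc2)c1Cc1c(OCc2ccccc2)c(C)c(OC)c(C(C)=O)c1OCc1ccccc1 | intermediate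
33 | (R)-2-methylbutanoic acid | CC[C@@H](C)C(=O)O | starting material
34 | (2R)-2-methylbutanoic trifluoroacetic anhydride | CC[C@@H](C)C(=O)OC(=O)C(F)(F)F | intermediate (not isolated)
35 | (2R)-1-[2,4,6-tris(benzyloxy)-3-(ArA-methyl)-5-(ArC-methyl)phenyl]-2-methylbutan-1-one | CC[C@@H](C)C(=O)c1c(OCc2ccccc2)c(Cc2c(OCc3ccccc3)c(C)c(OC)c(C(C)=O)c2OCc2ccccc2)c(OCc2ccccc2)c(Cc2c(OCc3ccccc3)c(C)c(OC)c(C(=O)C(C)C)c2OCc2ccccc2)c1OCc1ccccc1 | intermediate
36 | (2R)-1-(3-{[3-acetyl-2,6-dihydroxy-4-methoxy-5-methylphenyl]methyl}-5-{[2,6-dihydroxy-4-methoxy-3-methyl-5-(2-methylpropanoyl)phenyl]methyl}-2,4,6-trihydroxyphenyl)-2-methylbutan-1-one | CC[C@@H](C)C(=O)c1c(O)c(Cc2c(O)c(C)c(OC)c(C(C)=O)c2O)c(O)c(Cc2c(O)c(C)c(OC)c(C(=O)C(C)C)c2O)c1O | target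

**Count and risks**

Total step count: 17. Longest linear sequence: 11 steps (steps 7–13, then 14–17).

Step 14 (benzannulation). The electron-rich 3-siloxy vinylketene may dimerise or lose silicon before the ynol ether intercepts it, and reversible opening of the vinylcyclobutenone toward the unreactive dienylketene geometry may drain material into decomposition before the 6π closure. The fallback abandons the de novo construction and bridges a preformed ring B by Friedel–Crafts alkylation. Setting out from bromides 6 and 18, Stille coupling with (tributylstannyl)methanol (Pd(PPh3)4, dioxane, 100 °C) would give [3-acetyl-2,6-bis(benzyloxy)-4-methoxy-5-methylphenyl]methanol F1 and [2,6-bis(benzyloxy)-4-methoxy-3-methyl-5-(2-methylpropanoyl)phenyl]methanol F2. Acid-catalysed benzylation of excess phloroglucinol with F1 (p-TsOH cat., dioxane, rt) would give 2-(ArA-methyl)benzene-1,3,5-triol F3, and a second such alkylation of F3 with F2 would give triol 31. The route is rejoined at 31, which is benzylated as in the second half of step 15.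

Step 16 (acylation at B1). Attack at the crowded B1 position may be too slow, acid may induce loss or migration of an arylmethyl link from the very electron-rich ring B, and partial enolisation may erode the configuration. The fallback reverses the order: deprotect first, acylate last, under the classical conditions used for α-branched acylphloroglucinols. Setting out from 32, hydrogenolysis (H2, 10% Pd/C, EtOAc–MeOH) would give 2-[(3-acetyl-2,6-dihydroxy-4-methoxy-5-methylphenyl)methyl]-4-{[2,6-dihydroxy-4-methoxy-3-methyl-5-(2-methylpropanoyl)phenyl]methyl}benzene-1,3,5-triol F4. (R)-2-Methylbutanoyl chloride F5, made from 33 with oxalyl chloride, would then acylate F4 at its only free ring carbon (AlCl3, PhNO2, 0 °C to rt), arriving directly at target 36.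

Step 15 (desilylation and benzylation). The phloroglucinol phenoxide may be benzylated on carbon (at B1, or with dearomatisation at B3/B5), and etherification of the hindered B4 hydroxyl may stay incomplete. The fallback protects stepwise so that the tri-phenoxide is never formed. Setting out from 30, benzylation of its single phenol (BnBr, K2CO3, acetone, 50 °C), whose ortho carbons are substituted and whose para carbon is screened by two silyloxy groups, would give 1-(benzyloxy)-2-(ArA-methyl)-6-(ArC-methyl)-3,5-bis(triisopropylsilyloxy)benzene F6. Buffered fluoride (Bu4NF, AcOH, THF, 0 °C) would release 5-(benzyloxy)-4-(ArA-methyl)-6-(ArC-methyl)benzene-1,3-diol F7, and its etherification (BnBr, K2CO3, acetone, reflux) returns to 32.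

Further compounds
F1 | step 14 | [3-acetyl-2,6-bis(benzyloxy)-4-methoxy-5-methylphenyl]methanol | OCc1c(OCc2ccccc2)c(C)c(OC)c(C(C)=O)c1OCc1ccccc1
F2 | step 14 | [2,6-bis(benzyloxy)-4-methoxy-3-methyl-5-(2-methylpropanoyl)phenyl]methanol | OCc1c(OCc2ccccc2)c(C)c(OC)c(C(=O)C(C)C)c1OCc1ccccc1
F3 | step 14 | 2-{[3-acetyl-2,6-bis(benzyloxy)-4-methoxy-5-methylphenyl]methyl}benzene-1,3,5-triol | Oc1cc(O)c(Cc2c(OCc3ccccc3)c(C)c(OC)c(C(C)=O)c2OCc2ccccc2)c(O)c1
F4 | step 16 | 2-[(3-acetyl-2,6-dihydroxy-4-methoxy-5-methylphenyl)methyl]-4-{[2,6-dihydroxy-4-methoxy-3-methyl-5-(2-methylpropanoyl)phenyl]methyl}benzene-1,3,5-triol | Oc1cc(O)c(Cc2c(O)c(C)c(OC)c(C(=O)C(C)C)c2O)c(O)c1Cc1c(O)c(C)c(OC)c(C(C)=O)c1O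
F5 | step 16 | (R)-2-methylbutanoyl chloride | CC[C@@H](C)C(=O)Cl
F6 | step 15 | 1-(benzyloxy)-2-(ArA-methyl)-6-(ArC-methyl)-3,5-bis(triisopropylsilyloxy)benzene | c1ccccc1COc1c(Cc2c(OCc3ccccc3)c(C)c(OC)c(C(=O)C(C)C)c2OCc2ccccc2)c(O[Si](C(C)C)(C(C)C)C(C)C)cc(O[Si](C(C)C)(C(C)C)C(C)C)c1Cc1c(OCc2ccccc2)c(C)c(OC)c(C(C)=O)c1OCc1ccccc1
F7 | step 15 | 5-(benzyloxy)-4-(ArA-methyl)-6-(ArC-methyl)benzene-1,3-diol | Oc1cc(O)c(Cc2c(OCc3ccccc3)c(C)c(OC)c(C(=O)C(C)C)c2OCc2ccccc2)c(OCc2ccccc2)c1Cc1c(OCc2ccccc2)c(C)c(OC)c(C(C)=O)c1OCc1ccccc1
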